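The data were computed on assumed constants, noise included.

If a single-handed free catalyst turns a racemate with a partner and both mirror-image substrates give product, the useful number is how the yield divides between the two hands.

| setting | Wednesday's | Saturday's | flask |
|---|---|---|---|
| left-handed substrate | 0.50 M | 0.50 M | 0.50 M |
| right-handed substrate | 0.50 M | 0.50 M | 0.50 M |
| partner | 3 equiv | 3 equiv | 3.00 equiv |
| free catalyst | 0.2 mol% | 0.2 mol% | 0.2 mol% |
| racemization catalyst | 7.5 mol% | 11 mol% | 15 mol% |
| added ligand | 3.6 mM | 3.6 mM | 3.6 mM |
| remark | run made earlier | run made earlier |  |
| time |  |  | 5.0 min |

Wednesday's run and Saturday's run differ in racemization catalyst, 7.5 mol% against 11 mol%, and the new flask carries 15 mol%.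

- Wednesday's (time / min: left-handed product / %, right-handed product / %): 1.33: 13.3, 5.6; 2.50: 23.5, 10.5; 4.00: 30.0, 11.6; 5.00: 34.7, 16.4; 6.00: 37.5, 17.0
- Saturday's (time / min: left-handed product / %, right-handed product / %): 0.500: 7.4, 4.2; 0.833: 10.1, 4.0; 1.50: 16.0, 7.7; 3.00: 25.7, 9.7; 6.00: 37.8, 16.3

(readings scatter by 1 percentage point)

- free catalyst is single-handed; left-handed substrate and right-handed substrate are mirror images of each other, charged as a racemate, each of them at the stated concentration
- an excess is the difference of the two amounts in percent of their sum
- an excess is below zero if the other one leads

But at 6.00 min Wednesday's run holds 54.5% of product and Saturday's run 54.1%, so the two tables can be pooled.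

Summed over both tables, left-handed product over right-handed product gives 2.29. This is the split ratio, the left-handed product made per amount of right-handed product, averaged over the run. Right-handed product is then the yield divided by one more than the ratio, and the excess is the ratio less one over the ratio plus one.

Within the scatter of these readings the mean costs little: readings up to 1.50 min give 2.18 and those at 6.00 min give 2.26.

1. left-handed product and right-handed product together, in percent of the left-handed substrate and right-handed substrate charged together, at 5.0 min
2. excess of left-handed product over right-handed product in the product at 5.0 min
3. whether the exchange between left-handed substrate and right-handed substrate keeps pace with the reaction: how far the product's excess at 5.0 min gets from its value without exchange to its value with instant exchange (above 80% keeps pace, below 20% hardly takes part, else lags behind)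

The reckoning here takes Wednesday's yield at 5.00 min, 51.1%, and an excess of 39.2%. The split ratio takes no side on the pace.

The forecast says 48% (45% to 51.5%), lower than this yield, with an excess of 39.5% (35% to 44%). On the pace it says keeps pace: “Exchange therefore appears fast, though the evidence is only moderate”.

The flask gives a yield of 49.5% and an excess of 42.2%, and its exchange lags behind, getting 44% of the way from the excess without exchange to the excess with instant exchange.

    partner + free catalyst + left-handed substrate → free catalyst + left-handed product (k = 5.03 M⁻² s⁻¹)
    racemization catalyst → spent catalyst (k = 2.22 × 10⁻⁵ s⁻¹)
    left-handed substrate + racemization catalyst ⇌ right-handed substrate + racemization catalyst, rate k3*[racemization catalyst]*[left-handed substrate] forward; the back reaction follows from the equilibrium constant (k = 0.0475 M⁻¹ s⁻¹)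
    free catalyst + added ligand ⇌ idle complex, settled at all times (K = 220 M⁻¹)
    partner + free catalyst + right-handed substrate → free catalyst + right-handed product (k = 1.71 M⁻² s⁻¹)

The selectivity factor, the ratio of the two rate constants, is 2.94. In this flask the split ratio turns the yield into 15.0% of right-handed product, against 14.3% in the flask at 5.00 min. The neighbouring flask with 0.34 mol% of free catalyst yields 65.0%, which the split ratio turns into 19.8% of right-handed product, and that flask holds 20.0%.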